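## Retrosynthetic overview

1. Locants follow tricyclo[5.3.1.0(1,5)]undecane numbering: C1 ring-fusion quaternary carbon, C3 the CH carrying the 2-hydroxypropan-2-yl group, C5 ring-fusion CH, C7 methyl-bearing bridgehead, C8–C10 the enolised diketone bridge, C11 the bridging ketone. The C9 acyl group is disconnected last: C-acylation of des-acyl trione 19 with (2R)-2-methylbutanoic acid.
2. Key disconnection of 19: the C7–C11 and C1–C10 bonds. The six-membered ring C1–C10–C9–C8–C7–C11 is a 1,3,5-tricarbonyl array in which C11 is an acyl carbon and its α-carbon C1 is the next nucleophile, so both bonds are Claisen retrons. This leads to β-keto ester 17.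
3. Enabling feature: the oxygen of the hydroxypropyl group on C3 is cis-1,3 to C11 across the cyclopentane C1–C5. C11 is therefore stored as a bridged δ-lactone of that alcohol (a 3-oxabicyclo[3.2.1]octan-2-one). The lactone is the acyl donor, makes C1–H a non-enolisable bridgehead until the first bond exists, and releases the free tertiary alcohol of the target.
4. 17 comes from keto lactone 10 (methylenation; hydroboration anti to the lactone bridge with B-alkyl Suzuki coupling; isomerisation; Roskamp homologation). 10 comes from cyclopentanone diester 8 (Grignard addition, lactonisation). 8 comes from 2,2-dimethylsuccinic anhydride, methyl acrylate and an Evans oxazolidinone (asymmetric Michael addition, Dieckmann condensation).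
5. Ring order: cyclopentane (step 4); temporary lactone ring (step 5); in step 10 the cyclopentanone ring C1–C5–C6–C7–C11, then the six-membered trione ring, with the lactone ring opened. C7 and the two side-chain centres enter as epimer mixtures and converge.

Key step: step 10

Remark 1: the side-chain stereocentre of the target is R as drawn, so (2R)-2-methylbutanoic acid is used; it and the other starting materials (1, 2, 5, 12, 16) are assumed to be commercial.
Remark 2: enolates, amides and alkoxides that are only conjugate bases of a numbered compound are not numbered separately; all other in-flask intermediates are.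

## Route

Step 1
Reactants: 1 (4S)-4-benzyl-1,3-oxazolidin-2-one; 2 3,3-dimethyloxolane-2,5-dione (2,2-dimethylsuccinic anhydride)
Product: 4 methyl 4-[(4S)-4-benzyl-2-oxo-1,3-oxazolidin-3-yl]-2,2-dimethyl-4-oxobutanoate, via lithium carboxylate 3 (not isolated)
Conditions: n-BuLi, THF, −78 °C; then 2, −78 to 0 °C; then MeI, DMF, rt
Reagents that add atoms: iodomethane, CI
Why: N-acylation of the lithiated oxazolidinone by the cyclic anhydride should occur at the carbonyl next to CH2 and not at the one next to the quaternary carbon, and the lithium carboxylate is then O-methylated in the same flask (SN2 esterification); no stereocentre is formed.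

Step 2
Reactants: 4 methyl 4-[(4S)-4-benzyl-2-oxo-1,3-oxazolidin-3-yl]-2,2-dimethyl-4-oxobutanoate; 5 methyl acrylate
Product: 6 dimethyl (3S)-3-{[(4S)-4-benzyl-2-oxo-1,3-oxazolidin-3-yl]carbonyl}-2,2-dimethylhexanedioate
Conditions: TiCl4, i-Pr2NEt, CH2Cl2, 0 °C; then 5, 0 °C to rt
Reagents that add atoms: none
Why: Evans asymmetric Michael addition, in which the chelated chlorotitanium Z-enolate of 4 adds to the acrylate from the face opposite the benzyl group (same sense as an Evans alkylation) and so sets the future C3 stereocentre.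

Step 3
Reactants: 6 dimethyl (3S)-3-{[(4S)-4-benzyl-2-oxo-1,3-oxazolidin-3-yl]carbonyl}-2,2-dimethylhexanedioate
Product: 7 dimethyl (3S)-3-(methoxycarbonyl)-2,2-dimethylhexanedioate
Conditions: NaOMe (1.1 equiv), MeOH/THF, 0 °C; aq. NH4Cl
Reagents that add atoms: sodium methoxide, C[O-].[Na+]
Why: Transesterification of the N-acyloxazolidinone, in which methoxide attacks the more electrophilic exocyclic imide carbonyl and releases the auxiliary; at 0 °C the hindered α-stereocentre next to the quaternary carbon should not epimerise.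

Step 4
Reactants: 7 dimethyl (3S)-3-(methoxycarbonyl)-2,2-dimethylhexanedioate
Product: 8 dimethyl (4S)-3,3-dimethyl-2-oxocyclopentane-1,4-dicarboxylate (C1 epimers and enol)
Conditions: KOt-Bu (1.1 equiv), THF, 0 °C, 30 min; AcOH
Reagents that add atoms: none
Why: Dieckmann condensation, in which only the enolate of the CH2CO2Me arm can reach an ester through a five-membered transition state (the alternatives are four-membered rings), and the product is held as its β-keto ester enolate, so one equivalent of base and a short time at 0 °C should spare the stereocentre.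

Step 5
Reactants: 8 dimethyl (4S)-3,3-dimethyl-2-oxocyclopentane-1,4-dicarboxylate
Product: 10 (1R,5S)-4,4,6,6-tetramethyl-3-oxabicyclo[3.2.1]octane-2,7-dione, via hydroxy keto ester 9 (not isolated)
Conditions: MeMgBr (4.5 equiv), THF, −20 to 0 °C; aq. NH4Cl; then PPTS (cat.), toluene, 110 °C, 4 Å molecular sieves
Reagents that add atoms: methylmagnesium bromide, C[Mg]Br
Why: The first equivalent of Grignard reagent turns the β-keto ester into its magnesium enolate, which protects the ketone and the conjugated ester so that double addition occurs only at the isolated ester, and acid-catalysed lactonisation then draws the epimerisable C1 ester to the face of the tertiary alcohol (cis-1,3) and fixes it as the bridgehead of a non-enolisable β-keto δ-lactone.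

Step 6
Reactants: 10 (1R,5S)-4,4,6,6-tetramethyl-3-oxabicyclo[3.2.1]octane-2,7-dione
Product: 11 (1R,5S)-4,4,6,6-tetramethyl-7-methylidene-3-oxabicyclo[3.2.1]octan-2-one
Conditions: Zn, CH2Br2, TiCl4, THF/CH2Cl2, 0 °C to rt
Reagents that add atoms: dibromomethane, BrCBr
Why: Lombardo methylenation is non-basic, selective for ketones over lactones and effective on hindered ketones flanked by quaternary carbons; no stereocentre is touched.

Step 7
Reactants: 11 (1R,5S)-4,4,6,6-tetramethyl-7-methylidene-3-oxabicyclo[3.2.1]octan-2-one; 12 2-bromoprop-2-en-1-ol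
Product: 14 (1R,5S,7R)-7-[2-(hydroxymethyl)prop-2-en-1-yl]-4,4,6,6-tetramethyl-3-oxabicyclo[3.2.1]octan-2-one, via alkylborane 13 (not isolated)
Conditions: 9-BBN dimer, THF, 60 °C; then 12, Pd(dppf)Cl2 (5 mol %), AsPh3 (5 mol %), aq. K3PO4, DMF, 50 °C
Reagents that add atoms: none
Why: Hydroboration puts boron on the terminal carbon and delivers hydrogen to the ring carbon from the open face of the cyclopentane, anti to the lactone bridge, so the new CH2 group ends syn to the lactone (7R), and B-alkyl Suzuki–Miyaura coupling of the primary borane with the vinyl bromide then forms the C–C bond without touching that centre.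

Step 8
Reactants: 14 (1R,5S,7R)-7-[2-(hydroxymethyl)prop-2-en-1-yl]-4,4,6,6-tetramethyl-3-oxabicyclo[3.2.1]octan-2-one
Product: 15 2-methyl-3-[(1R,5S,7R)-4,4,6,6-tetramethyl-2-oxo-3-oxabicyclo[3.2.1]octan-7-yl]propanal (both C2 epimers)
Conditions: [Ir(cod)(PCy3)(py)]PF6 (2 mol %, activated with H2 for 2 min, then Ar), THF, rt
Reagents that add atoms: none
Why: Metal hydride catalysed redox isomerisation of a 2-substituted primary allylic alcohol to the α-methyl aldehyde; the new α-centre forms as a mixture, which is harmless because it is planarised in step 10.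

Step 9
Reactants: 15 2-methyl-3-[(1R,5S,7R)-4,4,6,6-tetramethyl-2-oxo-3-oxabicyclo[3.2.1]octan-7-yl]propanal; 16 ethyl diazoacetate
Product: 17 ethyl 4-methyl-3-oxo-5-[(1R,5S,7R)-4,4,6,6-tetramethyl-2-oxo-3-oxabicyclo[3.2.1]octan-7-yl]pentanoate (both C4 epimers)
Conditions: SnCl2 (10 mol %), CH2Cl2, rt
Reagents that add atoms: none
Why: Roskamp homologation, in which Lewis acid catalysed addition of the diazo ester to the aldehyde and a 1,2-hydride shift with loss of N2 give the β-keto ester directly under conditions too mild to affect the lactone.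

Step 10
Reactants: 17 ethyl 4-methyl-3-oxo-5-[(1R,5S,7R)-4,4,6,6-tetramethyl-2-oxo-3-oxabicyclo[3.2.1]octan-7-yl]pentanoate
Product: 19 (1R,3S,5S,7S)-8-hydroxy-3-(2-hydroxypropan-2-yl)-4,4,7-trimethyltricyclo[5.3.1.0(1,5)]undec-8-ene-10,11-dione, via diquinane keto ester 18 (not isolated)
Conditions: LDA (3.3 equiv), THF, −78 to 0 °C, then 45 °C; 1 M HCl
Reagents that add atoms: none
Why: LDA removes first the C2 proton of the β-keto ester and then the γ-methine; the γ-carbon of this dianion adds to the lactone carbonyl, whose collapse opens the lactone to diquinanone 18 and frees the tertiary alkoxide, after which the third equivalent of base enolises the ring-fusion α-CH of the new ketone and this enolate acylates on the ester carbonyl with loss of ethoxide, ending as the stabilised enolate of the cyclic β-diketone, a vinylogous acid that makes the sequence irreversible. The closest known reaction types are the γ-acylation of β-keto ester dianions by esters and lactones and the Dieckmann closure used for bridged acylphloroglucinol-type triones. The cyclopentanone ring (C1–C5–C6–C7–C11) closes 5-exo-trig by carbanion attack on the lactone carbonyl, and the six-membered ring (C1–C10–C9–C8–C7–C11) closes 6-exo-trig by enolate attack on the ester, which turns the diquinane into the bicyclo[3.2.1]octane. The quaternary centre C7 is set from a planar enolate, so both epimers of 17 converge: only the mode that places the acyl chain on the convex face, cis to the ring-fusion hydrogens, can bridge to C1, and the other epimer of 18 can return by retro-Claisen attack of the neighbouring alkoxide; the quaternary centre C1 is dictated by the obligatory cis fusion of the two five-membered rings, and C3 and C5 are untouched. The step needs γ-deprotonation in preference to enolisation of the acyl donor, and C- in preference to O-acylation: the α-CH of the lactone is a bridgehead of the bicyclo[3.2.1] system and cannot enolise, so the γ-methine is the only second acidic site of 17, and any enol lactone from O-acylation is drained to the C-acylated enolate under the equilibrating conditions.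

Step 11
Reactants: 19 (1R,3S,5S,7S)-8-hydroxy-3-(2-hydroxypropan-2-yl)-4,4,7-trimethyltricyclo[5.3.1.0(1,5)]undec-8-ene-10,11-dione; 20 (2R)-2-methylbutanoic acid
Product: 22 (1S,3S,5S,7S)-8-hydroxy-3-(2-hydroxypropan-2-yl)-4,4,7-trimethyl-9-[(2R)-2-methylbutanoyl]tricyclo[5.3.1.0(1,5)]undec-8-ene-10,11-dione (CNP0207052.1), via enol ester 21 (not isolated)
Conditions: DCC (1.2 equiv), DMAP (1.2 equiv), CH2Cl2, 0 °C to rt
Reagents that add atoms: none
Why: Carbodiimide-mediated O-acylation of the cyclic β-diketone enol followed by DMAP-promoted O-to-C acyl migration (the standard entry to 2-acylcyclohexane-1,3-diones) should place the acyl group on C9, the only carbon between the two carbonyls, while the hindered tertiary alcohol does not compete and the R α-centre of 20 is carried in without strong base.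

## Compound list

1 | (4S)-4-benzyl-1,3-oxazolidin-2-one | O=C1OC[C@H](Cc2ccccc2)N1 | starting material
2 | 3,3-dimethyloxolane-2,5-dione (2,2-dimethylsuccinic anhydride) | CC1(C)CC(=O)OC1=O | starting material
3 | lithium 4-[(4S)-4-benzyl-2-oxo-1,3-oxazolidin-3-yl]-2,2-dimethyl-4-oxobutanoate | [Li+].[O-]C(=O)C(C)(C)CC(=O)N1[C@@H](Cc2ccccc2)COC1=O | intermediate
4 | methyl 4-[(4S)-4-benzyl-2-oxo-1,3-oxazolidin-3-yl]-2,2-dimethyl-4-oxobutanoate | COC(=O)C(C)(C)CC(=O)N1[C@@H](Cc2ccccc2)COC1=O | intermediate
5 | methyl acrylate | C=CC(=O)OC | starting material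
6 | dimethyl (3S)-3-{[(4S)-4-benzyl-2-oxo-1,3-oxazolidin-3-yl]carbonyl}-2,2-dimethylhexanedioate | COC(=O)CC[C@H](C(=O)N1[C@@H](Cc2ccccc2)COC1=O)C(C)(C)C(=O)OC | intermediate
7 | dimethyl (3S)-3-(methoxycarbonyl)-2,2-dimethylhexanedioate | COC(=O)CC[C@H](C(=O)OC)C(C)(C)C(=O)OC | intermediate
8 | dimethyl (4S)-3,3-dimethyl-2-oxocyclopentane-1,4-dicarboxylate (C1 epimers and enol) | COC(=O)C1C[C@H](C(=O)OC)C(C)(C)C1=O | intermediate
9 | methyl (4S)-4-(2-hydroxypropan-2-yl)-3,3-dimethyl-2-oxocyclopentane-1-carboxylate (C1 epimers) | COC(=O)C1C[C@H](C(C)(C)O)C(C)(C)C1=O | intermediate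
10 | (1R,5S)-4,4,6,6-tetramethyl-3-oxabicyclo[3.2.1]octane-2,7-dione | O=C1C(C)(C)[C@@H]2C[C@H]1C(=O)OC2(C)C | intermediate
11 | (1R,5S)-4,4,6,6-tetramethyl-7-methylidene-3-oxabicyclo[3.2.1]octan-2-one | C=C1C(C)(C)[C@@H]2C[C@H]1C(=O)OC2(C)C | intermediate
12 | 2-bromoprop-2-en-1-ol | OCC(Br)=C | starting material
13 | (1R,5S,7R)-7-[(9-borabicyclo[3.3.1]nonan-9-yl)methyl]-4,4,6,6-tetramethyl-3-oxabicyclo[3.2.1]octan-2-one | B1(C[C@H]4C(C)(C)[C@@H]5C[C@H]4C(=O)OC5(C)C)C2CCCC1CCC2 | intermediate
14 | (1R,5S,7R)-7-[2-(hydroxymethyl)prop-2-en-1-yl]-4,4,6,6-tetramethyl-3-oxabicyclo[3.2.1]octan-2-one | OCC(=C)C[C@H]1C(C)(C)[C@@H]2C[C@H]1C(=O)OC2(C)C | intermediate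
15 | 2-methyl-3-[(1R,5S,7R)-4,4,6,6-tetramethyl-2-oxo-3-oxabicyclo[3.2.1]octan-7-yl]propanal (both C2 epimers) | O=CC(C)C[C@H]1C(C)(C)[C@@H]2C[C@H]1C(=O)OC2(C)C | intermediate
16 | ethyl diazoacetate | CCOC(=O)C=[N+]=[N-] | starting material
17 | ethyl 4-methyl-3-oxo-5-[(1R,5S,7R)-4,4,6,6-tetramethyl-2-oxo-3-oxabicyclo[3.2.1]octan-7-yl]pentanoate (both C4 epimers) | CCOC(=O)CC(=O)C(C)C[C@H]1C(C)(C)[C@@H]2C[C@H]1C(=O)OC2(C)C | intermediate
18 | ethyl 3-[(2S,3aR,5S,6aR)-5-(2-hydroxypropan-2-yl)-2,4,4-trimethyl-1-oxooctahydropentalen-2-yl]-3-oxopropanoate | CCOC(=O)CC(=O)[C@]1(C)C[C@H]2C(C)(C)[C@@H](C(C)(C)O)C[C@H]2C1=O | intermediate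
19 | (1R,3S,5S,7S)-8-hydroxy-3-(2-hydroxypropan-2-yl)-4,4,7-trimethyltricyclo[5.3.1.0(1,5)]undec-8-ene-10,11-dione | C1=C(O)[C@]2(C)C[C@H]3C(C)(C)[C@@H](C(C)(C)O)C[C@@]3(C1=O)C2=O | intermediate
20 | (2R)-2-methylbutanoic acid | CC[C@@H](C)C(O)=O | starting material
21 | (1R,3S,5S,7S)-3-(2-hydroxypropan-2-yl)-4,4,7-trimethyl-10,11-dioxotricyclo[5.3.1.0(1,5)]undec-8-en-8-yl (2R)-2-methylbutanoate | C1=C(OC(=O)[C@H](C)CC)[C@]2(C)C[C@H]3C(C)(C)[C@@H](C(C)(C)O)C[C@@]3(C1=O)C2=O | intermediate
22 | (1S,3S,5S,7S)-8-hydroxy-3-(2-hydroxypropan-2-yl)-4,4,7-trimethyl-9-[(2R)-2-methylbutanoyl]tricyclo[5.3.1.0(1,5)]undec-8-ene-10,11-dione (CNP0207052.1) | CC[C@@H](C)C(=O)C1=C(O)[C@]2(C)C[C@H]3C(C)(C)[C@@H](C(C)(C)O)C[C@@]3(C1=O)C2=O | target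

## Step count and risks

Total number of steps: 11, all in one linear sequence. Longest linear sequence: 11 steps (from 1 and 2 to 22).

Steps most likely to fail:

**Step 10.** Deprotonation at the tertiary γ-carbon may be incomplete, intermolecular Claisen condensation may compete, or the sequence may stall after the first acylation because the ester of an enolised β-keto ester is a poor electrophile. The fallback builds the trione by an Effenberger annulation on a preformed diquinanone. It sets out from aldehyde 15 and comes back to the route at 19. Pinnick oxidation (NaClO2, NaH2PO4, 2-methylbut-2-ene) should give the carboxylic acid F1, and Me3SiCHN2 in MeOH the methyl ester F2. LDA should then close the simple ester enolate (the only acidic C–H, the lactone α-CH being a bridgehead) onto the lactone carbonyl to give the bicyclic β-keto ester F3. Krapcho dealkoxycarbonylation (LiCl, wet DMSO, 150 °C) should give the methyl ketone F4. Me3SiOTf/Et3N should give the bis-silyl compound F5 (silyl enol ether and silyl ether). Malonyl dichloride, then aqueous KOH with BnEt3NCl and an acidic work-up, should acylate both α-carbons of the ketone and remove the silyl groups to give 19.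

**Step 7.** Hydrogen may be delivered to the wrong face of the exocyclic alkene, transmetalation of the β-branched borane may be slow, or β-hydride elimination may occur at the alkylpalladium stage. The fallback sets the same stereocentre by heterogeneous hydrogenation in the monocyclic series. It sets out from 9 (isolated after the Grignard addition) and comes back to the route at 15. Et3SiOTf/2,6-lutidine should give the triethylsilyl ether F6, and NaH/PhNTf2 the enol triflate F7. B-alkyl Suzuki coupling with the borane reagent F8 (from tert-butyldimethyl[(2-methylprop-2-en-1-yl)oxy]silane and 9-BBN) should give the tetrasubstituted enoate F9. Hydrogenation (H2, Rh/Al2O3, elevated pressure) from the face opposite the bulky silyloxypropyl group should give the all-cis diester F10. HF·pyridine, then PPTS in hot toluene, should remove both silyl groups and close the lactone to the hydroxy lactone F11. Dess–Martin oxidation of F11 should give 15.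

**Step 5.** The Grignard reagent may enolise the isolated ester instead of adding (loss of configuration at the adjacent centre), may attack the ketone if enolate protection is incomplete, or the tertiary alcohol may dehydrate during lactonisation. The fallback masks the β-keto ester covalently before the addition. It sets out from 8 and comes back to the route at 9. HC(OMe)3 with TsOH in MeOH should give the methyl enol ether F12. MeMgBr should then add only to the saturated ester, the conjugated ester being a vinylogous carbonate, to give the tertiary alcohol F13. Aqueous HCl in THF should hydrolyse the enol ether to 9, which is lactonised to 10 as in the main route. If closure of the bridged β-keto lactone itself fails, the silyl ether sequence described for step 7 bypasses 10.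

## Further compounds

F1 | step 10 | 2-methyl-3-[(1R,5S,7R)-4,4,6,6-tetramethyl-2-oxo-3-oxabicyclo[3.2.1]octan-7-yl]propanoic acid | OC(=O)C(C)C[C@H]1C(C)(C)[C@@H]2C[C@H]1C(=O)OC2(C)C
F2 | step 10 | methyl 2-methyl-3-[(1R,5S,7R)-4,4,6,6-tetramethyl-2-oxo-3-oxabicyclo[3.2.1]octan-7-yl]propanoate | COC(=O)C(C)C[C@H]1C(C)(C)[C@@H]2C[C@H]1C(=O)OC2(C)C
F3 | step 10 | methyl (3aR,5S,6aR)-5-(2-hydroxypropan-2-yl)-2,4,4-trimethyl-1-oxooctahydropentalene-2-carboxylate (C2 epimers) | COC(=O)C1(C)C[C@H]2C(C)(C)[C@@H](C(C)(C)O)C[C@H]2C1=O
F4 | step 10 | (3aR,5S,6aR)-5-(2-hydroxypropan-2-yl)-2,4,4-trimethylhexahydropentalen-1(2H)-one (C2 epimers) | CC1C[C@H]2C(C)(C)[C@@H](C(C)(C)O)C[C@H]2C1=O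
F5 | step 10 | trimethylsilyl enol ether of F4 with the tertiary alcohol as trimethylsilyl ether | CC=1C[C@H]2C(C)(C)[C@@H](C(C)(C)O[Si](C)(C)C)C[C@H]2C=1O[Si](C)(C)C
F6 | step 7 | methyl (4S)-3,3-dimethyl-2-oxo-4-{2-[(triethylsilyl)oxy]propan-2-yl}cyclopentane-1-carboxylate | COC(=O)C1C[C@H](C(C)(C)O[Si](CC)(CC)CC)C(C)(C)C1=O
F7 | step 7 | methyl (4S)-3,3-dimethyl-4-{2-[(triethylsilyl)oxy]propan-2-yl}-2-{[(trifluoromethyl)sulfonyl]oxy}cyclopent-1-ene-1-carboxylate | COC(=O)C1=C(OS(=O)(=O)C(F)(F)F)C(C)(C)[C@@H](C(C)(C)O[Si](CC)(CC)CC)C1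
F8 | step 7 | 9-{3-[(tert-butyldimethylsilyl)oxy]-2-methylpropyl}-9-borabicyclo[3.3.1]nonane | CC(CO[Si](C)(C)C(C)(C)C)CB1C2CCCC1CCC2
F9 | step 7 | methyl (4S)-2-{3-[(tert-butyldimethylsilyl)oxy]-2-methylpropyl}-3,3-dimethyl-4-{2-[(triethylsilyl)oxy]propan-2-yl}cyclopent-1-ene-1-carboxylate | COC(=O)C1=C(CC(C)CO[Si](C)(C)C(C)(C)C)C(C)(C)[C@@H](C(C)(C)O[Si](CC)(CC)CC)C1
F10 | step 7 | methyl (1R,2R,4S)-2-{3-[(tert-butyldimethylsilyl)oxy]-2-methylpropyl}-3,3-dimethyl-4-{2-[(triethylsilyl)oxy]propan-2-yl}cyclopentane-1-carboxylate (all-cis) | CC(CO[Si](C)(C)C(C)(C)C)C[C@H]1C(C)(C)[C@@H](C(C)(C)O[Si](CC)(CC)CC)C[C@H]1C(=O)OC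
F11 | step 7 | (1R,5S,7R)-7-(3-hydroxy-2-methylpropyl)-4,4,6,6-tetramethyl-3-oxabicyclo[3.2.1]octan-2-one | OCC(C)C[C@H]1C(C)(C)[C@@H]2C[C@H]1C(=O)OC2(C)C
F12 | step 5 | dimethyl (4S)-2-methoxy-3,3-dimethylcyclopent-1-ene-1,4-dicarboxylate | COC(=O)C1=C(OC)C(C)(C)[C@@H](C(=O)OC)C1
F13 | step 5 | methyl (4S)-4-(2-hydroxypropan-2-yl)-2-methoxy-3,3-dimethylcyclopent-1-ene-1-carboxylate | COC(=O)C1=C(OC)C(C)(C)[C@@H](C(C)(C)O)C1
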